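## Structural features

The target is one eleven-membered carbocycle, numbered from the quaternary carbon C1 through C2 to C11. It holds three ring alkenes: E-C2=C3, E-C6=C7 and Z-C9=C10 (C8 and C11 cis), the last two flanking the C8 ketone as a cross-conjugated dienone. C1 carries a methyl group and a 3-hydroxy-4-methylpent-4-enyl chain (C1′ to C4′) whose allylic carbinol C3′ (S) is remote from all other stereocentres. C4 (R, 3-methylbut-2-enoate) and C5 (R, tertiary methyl carbinol) are vicinal and syn, and C9 bears a hydroxymethyl group. The stereocentres form three isolated sets (C1; C4/C5; C3′), so each set needs its own asymmetric step. Fragile elements are the dienone with its α-hydroxymethyl group (conjugate addition, allylic transposition), the tertiary allylic alcohol vinylogous to the ketone, the unsaturated ester (deconjugation, migration to the C5 hydroxyl under base) and three allylic alcohols. The real difficulty is closing a medium ring with three defined alkenes and two fully substituted carbons, and fixing C4 next to C5, whose carbon substituents (methyl and alkenyl) differ little in size. The chosen closure exploits C4 as an allylic carbinol between the E-C2=C3 alkene and the non-enolisable C5: it is the adduct of an E-alkenyl metal at C3 and a C4 aldehyde, so the ring bond C3–C4, the C4 oxygen and the C4 stereocentre arise together.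

## Logic of the disconnections

**35 ⇒ 34 ⇒ 33 ⇒ 32.** Three O–Si bonds are cut and the C8 ketone is returned to a 4-methoxybenzyl-protected carbinol. The dienone and the free hydroxyls are the most fragile parts, so they are unveiled last. The gain is a robust, fully protected macrocycle. The demand is a mild fluoride source and an oxidant that leaves the ester and silyl ethers alone.

**32 ⇒ 30 + 31.** The C4 O–acyl bond is cut. Late acylation keeps the unsaturated ester away from organometallics and hydrides. The forward step must acylate a hindered secondary alcohol without deconjugating the acyl group.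

**30 ⇒ 28 (key).** The ring bond C3–C4 is cut to an E-vinyl iodide at C3 and an aldehyde at C4. This removes the ring and one stereocentre in one stroke and leaves an acyclic chain built from two fragments. The forward step needs aldehyde-only reactivity, retention of alkene geometry, high dilution and external control of the C4 face. The descriptors of 28 and 30 were checked against 35 (1S, 5R, 3′S, and 4R after closure); they agree, and C8 is arbitrary because it is oxidised later.

**28 ⇒ 27 ⇒ 25 ⇒ 24.** The C4 aldehyde is traced to a primary triethylsilyl ether and the C3–I bond to a terminal alkyne, and the C8 ether O–C bond is cut. The alkyne is the refinement over a late olefination of a C2 aldehyde: it is carried from an early stage, needs no fourth orthogonal oxygen protecting group, and becomes the E-iodide only after the other iodide has been used. The forward steps must be regioselective (hydrometalation) and must distinguish a primary triethylsilyl ether from tertiary triethylsilyl and tert-butyldimethylsilyl ethers.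

**24 ⇒ 17 + 22.** The C8–C9 bond is cut between a Z-alkenyl iodide (C9) and an enal (C8). This splits the chain into a C9–C11/C1–C3/side-chain fragment and a C4–C8 fragment of very different size. The forward addition must keep the C9=C10 geometry and add 1,2; the C8 configuration need not be controlled.

**17 ⇒ 16 ⇒ 14 ⇒ 13.** Two O–Si bonds are cut and the C3′ carbinol with its isopropenyl group is traced to a trisubstituted epoxide and then to the prenyl-type alkene. The stereocentre C3′ then comes from a catalyst-controlled epoxidation of the only electron-rich alkene. The isomerisation must remove a methyl proton and leave the C3′–O bond intact.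

**13 ⇒ 12 ⇒ 9 + 10.** The C9=C10 double bond is cut (carbonyl olefination) after adjusting the C9 ester to the alcohol. The stabilised iodo ylide sets the iodide cis to C11, which is the geometry needed for C8 later.

**9 ⇒ 7 ⇒ 6 ⇒ 5 ⇒ 4.** The C10–C11 bond (one-carbon homologation of the C11 aldehyde) and the C2≡C3 bond (C3 added to the C2 aldehyde) are cut. Both arms of the quaternary carbon then derive from the aldehyde and the siloxymethyl group of one precursor. None of these steps can touch C1, which has no α-hydrogen.

**4 ⇒ 3 ⇒ 2 ⇒ 1.** The C1–C11 bond is cut in the sense of a 1,2-shift of the siloxymethyl group onto the tertiary epoxide carbon. The epoxide comes from asymmetric epoxidation of the allylic alcohol 1. The quaternary stereocentre is thus bought with a reagent-controlled epoxidation and a stereospecific rearrangement.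

**22 ⇒ 21 ⇒ 19 + 20; 19 ⇒ 18.** The C6=C7 alkene is cut by metathesis logic, with C7 and C8 coming from 20, and the C6–C7 carbon is traced to a sulfur ylide opening the epoxide of 18. C5 is bought from the chiral pool and is never touched. The metathesis must be E-selective and tolerate a free tertiary allylic diol.

## Other disconnections considered

**Alternative 1:** The cut is at C10–C11 and C8–C9 around the trisubstituted alkene, with no ring closed. In the forward step the neopentyl iodide A2 would be lithiated and turned into an organocopper reagent. This would add syn to methyl propiolate A3, and the resulting α-cuprioacrylate would be trapped by the enal A4 to give A1.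
- In favour: C9=C10, the C9 ester (later the hydroxymethyl group) and the C8 carbinol arise in one operation. The quaternary carbon is used in its natural sense, the rearranged aldehyde becoming C2 and the siloxymethyl carbon C11. Relative to steps 5–9 and 16 of the chosen plan it should save about two operations; on step economy it is the better plan for this segment.
- Against: the organocopper reagent sits on a neopentyl carbon and must be used stoichiometrically in the most valuable fragment. The α-cuprioacrylate can equilibrate through an allenoate above about −78 °C, which would erase the alkene geometry. 1,2- versus 1,4-trapping by an enal is not assured.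
- Correction to the drawing of A1: the alkene is correct, but by the sequence rules it is E at this stage, because the ester outranks the C8 carbinol carbon; it becomes Z only once the ester is reduced.
- Comparison: A1 does not close the ring and creates C8 without control, as step 16 does, so it is an equal there. It is an alternative to steps 7–9 and 16, not to the ring closure, and could feed the same closure at C3–C4. The chosen sequence is longer, but each bond is made by a geometry-retaining step that can be checked separately.

**Alternative 2:** The cut is at C7–C8 and O–C6. In the forward step the aldoxime A6 would be oxidised to the conjugated nitrile oxide A7, which would add across the C6=C7 vinyl group to close the carbocycle and a bridging isoxazoline in A5.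
- In favour: C4, C5 and the ester are set in the acyclic series before closure, so the weak point of the chosen plan (the C4 face during macrocyclisation) does not exist; on stereocontrol this alternative is the better one. No organometallic reagent is needed, free hydroxyls are tolerated, and the isoxazoline masks the sensitive enone until late.
- Against: an eleven-membered ring with an E-alkene has to form in a dipolar cycloaddition, where dimerisation of A7 competes and the bridged regiochemistry is not guaranteed in a medium ring. A7 derives from a Z-configured enal oxime that can isomerise. After closure, N–O cleavage and dehydration must be done beside four alkenes and a β-hydroxy ketone that can undergo retro-aldol ring opening.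
- Comparison: the ring closure is a concerted cycloaddition under entropic penalty, against an irreversible carbonyl addition in the chosen plan. After closure it needs about as many steps as the chosen plan (four), so it is an equal on step count and weaker on reliability of the closure.

**Alternative 3:** The cut is at C8–C9 and C7–C8, with carbon monoxide as the C8 source. In the forward step zerovalent palladium would insert into the C9–I bond of A9, take up carbon monoxide and couple the acylpalladium species with the C7 stannane to give A8.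
- In favour: the dienone is formed directly, with no C8 protecting group and no oxidation, and A8 is one desilylation from the target. This is the shortest endgame of all plans, and C4/C5 are again set before closure; on both points it is better than the chosen plan.
- Against: A9 must carry a Z-configured α-branched vinyl iodide, an E-vinylstannane, the ester and a free tertiary alcohol at once. Coupling without carbon monoxide uptake would contract the ring by one carbon. The acylpalladium intermediate of a hindered alkenyl iodide forms slowly and may isomerise. Reductive elimination has to create a strained eleven-membered dienone that is itself sensitive to Lewis acids.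
- Comparison: mechanistically the ring is closed at the most strained and most electrophilic part of the molecule, whereas the chosen plan closes it at an sp3 carbinol and introduces the dienone afterwards. The chosen plan pays three extra steps after closure for a closure that rests on broader precedent.

Key step: step 20

Assumption: the C8 carbinol formed in step 16 arises as a mixture of epimers; the route is written and drawn for the 8R epimer, and both epimers converge at the oxidation in step 23.

## Route

Step 1
Reactants: 1 geraniol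
Product: 2 (2S,3S)-2,3-epoxygeraniol
Conditions: Ti(OiPr)4 (5 mol %), L-(+)-diethyl tartrate (7 mol %), t-BuOOH, 4 Å molecular sieves, CH2Cl2, −20 °C
Reagents that add atoms: tert-butyl hydroperoxide, CC(C)(C)OO
Why: Sharpless asymmetric epoxidation; only the allylic alcohol alkene reacts, and the L-tartrate complex delivers oxygen to the face that gives the 2S,3S epoxide.

Step 2
Reactants: 2 (2S,3S)-2,3-epoxygeraniol
Product: 3 tert-butyldimethylsilyl ether of 2
Conditions: t-BuMe2SiCl, imidazole, CH2Cl2, 0 °C to rt
Reagents that add atoms: tert-butyldimethylsilyl chloride, CC(C)(C)[Si](C)(C)Cl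
Why: Standard silylation of a primary alcohol; the bulky silyl ether is the migrating-group carrier needed in step 3.

Step 3
Reactants: 3 tert-butyldimethylsilyl ether of 2
Product: 4 (S)-2-[(tert-butyldimethylsilyloxy)methyl]-2,6-dimethylhept-5-enal
Conditions: MeAl(OAr)2 (Ar = 4-bromo-2,6-di-tert-butylphenyl, 20 mol %), CH2Cl2, −78 to −40 °C
Reagents that add atoms: none
Why: Lewis-acid-promoted rearrangement of an epoxy silyl ether to a β-siloxy aldehyde; the siloxymethyl group shifts anti to the breaking tertiary C–O bond, so the epoxide chirality is transferred to the quaternary carbon (future C1), which cannot epimerise.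

Step 4
Reactants: 4 (S)-2-[(tert-butyldimethylsilyloxy)methyl]-2,6-dimethylhept-5-enal
Product: 5 (R)-tert-butyl[(2-ethynyl-2,6-dimethylhept-5-en-1-yl)oxy]dimethylsilane
Conditions: MeC(O)C(N2)P(O)(OMe)2, K2CO3, MeOH, 0 °C to rt
Reagents that add atoms: dimethyl (1-diazo-2-oxopropyl)phosphonate, CC(=O)C(=[N+]=[N-])P(=O)(OC)OC
Why: Ohira–Bestmann (Seyferth–Gilbert) homologation of a non-enolisable aldehyde to the terminal alkyne C2≡C3, the masked E-vinyl iodide; the descriptor changes only because the priorities change.

Step 5
Reactants: 5 (R)-tert-butyl[(2-ethynyl-2,6-dimethylhept-5-en-1-yl)oxy]dimethylsilane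
Product: 6 (R)-2-ethynyl-2,6-dimethylhept-5-en-1-ol
Conditions: Bu4NF, THF, 0 °C to rt
Reagents that add atoms: none
Why: Fluoride cleavage of the only silyl ether present frees the neopentyl-type C11 alcohol.

Step 6
Reactants: 6 (R)-2-ethynyl-2,6-dimethylhept-5-en-1-ol
Product: 7 (R)-2-ethynyl-2,6-dimethylhept-5-enal
Conditions: Dess–Martin periodinane, CH2Cl2, 0 °C to rt
Reagents that add atoms: none
Why: Mild oxidation of a primary alcohol; the aldehyde has no α-hydrogen, so C1 is safe.

Step 7
Reactants: 7 (R)-2-ethynyl-2,6-dimethylhept-5-enal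
Product: 9 (S)-3-ethynyl-3,7-dimethyloct-6-enal, via enol ether 8 (not isolated)
Conditions: Ph3P(Cl)CH2OMe, KN(SiMe3)2 (excess), THF, 0 °C; then aq. HCl (1 M), THF, 0 °C to rt, short contact
Reagents that add atoms: (methoxymethyl)triphenylphosphonium chloride, COC[P+](c1ccccc1)(c1ccccc1)c1ccccc1.[Cl-]; water, O
Why: Wittig methoxymethylenation of a hindered aldehyde followed by enol ether hydrolysis gives the one-carbon homologue (C11H2–C10HO); excess ylide covers the acidic alkyne proton, and dilute acid with short contact limits carbonyl-ene cyclisation onto the remote alkene.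

Step 8
Reactants: 9 (S)-3-ethynyl-3,7-dimethyloct-6-enal; 10 ethyl (triphenylphosphoranylidene)acetate
Product: 12 ethyl (2Z,5S)-5-ethynyl-2-iodo-5,9-dimethyldeca-2,8-dienoate, via iodo ylide 11 (not isolated)
Conditions: 10 (1.6 equiv), N-iodosuccinimide (1.5 equiv), CH2Cl2, −20 °C; then 9, 0 °C to rt
Reagents that add atoms: N-iodosuccinimide, O=C1CCC(=O)N1I
Why: Iodination of the stabilised ylide and Wittig olefination in one flask; stabilised α-halo ylides place the ester trans to the alkyl chain, so iodine ends cis to C11 (Z).

Step 9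
Reactants: 12 ethyl (2Z,5S)-5-ethynyl-2-iodo-5,9-dimethyldeca-2,8-dienoate
Product: 13 (2Z,5S)-5-ethynyl-2-iodo-5,9-dimethyldeca-2,8-dien-1-ol
Conditions: i-Bu2AlH (2.5 equiv), CH2Cl2, −78 °C; aq. KNaC4H4O6 work-up
Reagents that add atoms: none
Why: 1,2-Reduction of an α,β-unsaturated ester to the allylic alcohol; the vinyl iodide and the alkyne are inert to the hydride at −78 °C.

Step 10
Reactants: 13 (2Z,5S)-5-ethynyl-2-iodo-5,9-dimethyldeca-2,8-dien-1-ol
Product: 14 (2Z,5S)-7-[(2S)-3,3-dimethyloxiran-2-yl]-5-ethynyl-2-iodo-5-methylhept-2-en-1-ol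
Conditions: L-fructose-derived Shi ketone (enantiomer of the usual catalyst, 30 mol %), KHSO5 (as 2KHSO5·KHSO4·K2SO4), K2CO3, Bu4NHSO4, MeCN/CH2(OMe)2/aq. buffer pH 10.5, 0 °C
Reagents that add atoms: potassium peroxymonosulfate, [K+].[O-]S(=O)(=O)OO
Why: Shi epoxidation; the chiral dioxirane attacks only the electron-rich trisubstituted alkene (the iodoalkene is deactivated), and the L-series ketone should give the S epoxide through the spiro transition state.

Step 11
Reactants: 14 (2Z,5S)-7-[(2S)-3,3-dimethyloxiran-2-yl]-5-ethynyl-2-iodo-5-methylhept-2-en-1-ol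
Product: 16 (2Z,5S,8S)-5-ethynyl-2-iodo-5,9-dimethyldeca-2,9-diene-1,8-diol, via bis(trimethylsilyl) ether 15 (not isolated)
Conditions: Me3SiOTf, DBU, toluene, −20 °C to rt; then K2CO3, MeOH
Reagents that add atoms: none
Why: Silyl triflate/amidine isomerisation of a trisubstituted epoxide to the allylic silyl ether: the tertiary C–O bond ionises and a methyl proton is lost, so the isopropenyl group forms and the C3′–O bond with its S configuration is retained; methanolysis removes both trimethylsilyl groups.

Step 12
Reactants: 16 (2Z,5S,8S)-5-ethynyl-2-iodo-5,9-dimethyldeca-2,9-diene-1,8-diol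
Product: 17 (2Z,5S,8S)-1,8-bis(tert-butyldimethylsilyloxy)-5-ethynyl-2-iodo-5,9-dimethyldeca-2,9-diene
Conditions: t-BuMe2SiOTf, 2,6-lutidine, CH2Cl2, −78 to 0 °C
Reagents that add atoms: tert-butyldimethylsilyl triflate, CC(C)(C)[Si](C)(C)OS(=O)(=O)C(F)(F)F
Why: Double silylation protects the primary and the secondary allylic alcohol in one operation.

Step 13
Reactants: 18 (S)-2-methylglycidol
Product: 19 (R)-2-methylbut-3-ene-1,2-diol
Conditions: Me3SI, n-BuLi (excess), THF, −10 °C to rt
Reagents that add atoms: trimethylsulfonium iodide, C[S+](C)C.[I-]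
Why: One-carbon homologation of an epoxide to an allylic alcohol by dimethylsulfonium methylide (attack at the CH2 terminus, then ylide-mediated elimination of dimethyl sulfide); the stereocentre is not a reaction site, and a Payne shift of the alkoxide is degenerate and returns the same enantiomer.

Step 14
Reactants: 19 (R)-2-methylbut-3-ene-1,2-diol; 20 crotonaldehyde
Product: 21 (R,E)-4,5-dihydroxy-4-methylpent-2-enal
Conditions: 20 (5 equiv), second-generation Hoveyda–Grubbs catalyst RuCl2(H2IMes)(=CH-C6H4-2-OiPr) (5 mol %), CH2Cl2, 40 °C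
Reagents that add atoms: none
Why: Olefin cross-metathesis of a free tertiary allylic alcohol with an enal; loss of propene drives the reaction and the conjugated product forms as the E isomer.

Step 15
Reactants: 21 (R,E)-4,5-dihydroxy-4-methylpent-2-enal
Product: 22 (R,E)-4-methyl-4,5-bis(triethylsilyloxy)pent-2-enal
Conditions: Et3SiOTf, 2,6-lutidine, CH2Cl2, −78 °C
Reagents that add atoms: triethylsilyl triflate, CC[Si](CC)(CC)OS(=O)(=O)C(F)(F)F
Why: The silyl triflate silylates the primary and the tertiary hydroxyl; the two triethylsilyl ethers are later told apart by their substitution (step 19).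

Step 16
Reactants: 17 (2Z,5S,8S)-1,8-bis(tert-butyldimethylsilyloxy)-5-ethynyl-2-iodo-5,9-dimethyldeca-2,9-diene; 22 (R,E)-4-methyl-4,5-bis(triethylsilyloxy)pent-2-enal
Product: 24 seco alkynol with the C8 carbinol (1S,5R,8R,3′S; C2≡C3 alkyne, C4H2OSiEt3, 5-OSiEt3, 9-CH2OSiMe2t-Bu, 3′-OSiMe2t-Bu), via alkenylchromium species 23 (not isolated)
Conditions: CrCl2 (4 equiv), NiCl2 (2 mol %), 22 (1.5 equiv), DMSO, rt
Reagents that add atoms: none
Why: Intermolecular Nozaki–Hiyama–Kishi coupling; the alkenylchromium reagent keeps the Z geometry (C8 ends cis to C11), adds 1,2 to the enal only and tolerates the acidic alkyne proton and all silyl ethers; C8 forms without control, which is accepted.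

Step 17
Reactants: 24 seco alkynol with the C8 carbinol
Product: 25 8-O-(4-methoxybenzyl) ether of 24
Conditions: 2-(4-methoxybenzyloxy)-4-methylquinoline, MeOTf, MgO, PhCF3, 0 °C to rt
Reagents that add atoms: 2-[(4-methoxybenzyl)oxy]-4-methylquinoline, COc1ccc(COc2cc(C)c3ccccc3n2)cc1
Why: Benzyl transfer from the N-methylated alkoxyquinolinium salt under buffered, near-neutral conditions; no alkoxide is formed (no silyl migration from the C9 siloxymethyl group) and no strong acid is present (no ionisation of the bis-allylic carbinol).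

Step 18
Reactants: 25 8-O-(4-methoxybenzyl) ether of 24
Product: 27 seco C3 (E)-vinyl iodide with C4H2OSiEt3, via alkenylzirconocene 26 (not isolated)
Conditions: Cp2Zr(H)Cl (1.5 equiv), THF, rt; then I2, 0 °C
Reagents that add atoms: iodine, II
Why: Hydrozirconation of a terminal alkyne is syn and places zirconium at the terminus, and iodinolysis proceeds with retention, so the E-vinyl iodide results; the alkyne reacts far faster than the 1,1-disubstituted and internal alkenes.

Step 19
Reactants: 27 seco C3 (E)-vinyl iodide with C4H2OSiEt3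
Product: 28 seco C3 vinyl iodide C4 aldehyde (1S,5R,8R,3′S)
Conditions: (COCl)2, DMSO, CH2Cl2, −78 to −30 °C; then Et3N, −78 to 0 °C
Reagents that add atoms: none
Why: Swern conditions convert a primary triethylsilyl ether directly into the aldehyde (silyl transfer to chloride, then the usual alkoxysulfonium ylide collapse), while tertiary triethylsilyl and tert-butyldimethylsilyl ethers stay; the aldehyde is non-enolisable.

Step 20
Reactants: 28 seco C3 vinyl iodide C4 aldehyde (1S,5R,8R,3′S)
Product: 30 macrocyclic C4 allylic alcohol (1S,2E,4R,5R,6E,8R,9Z), via alkenylchromium species 29 (not isolated)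
Conditions: CrCl2 (8 equiv), NiCl2 (cat.), N-[2-(4-isopropyl-4,5-dihydrooxazol-2-yl)-6-methylphenyl]methanesulfonamide (single antipode, 9 equiv), Et3N (9 equiv), THF, rt, slow addition of 28 to 0.002 M
Reagents that add atoms: none
Why: Zerovalent nickel, formed from NiCl2 and divalent chromium, inserts into the C3–I bond and hands the alkenyl group to chromium, giving the trivalent E-alkenylchromium species 29 with retention; this adds to the C4 aldehyde and forms C3–C4 and the chromium alkoxide of 30. The closest known reaction type is the Nozaki–Hiyama–Kishi macrocyclisation of ω-iodoalkenyl aldehydes to medium and large carbocyclic allylic alcohols, including runs with chromium-bound oxazoline–sulfonamide ligands. The eleven-membered ring closes in an 11-exo-trig mode (C3 attacks the carbonyl carbon, oxygen stays exocyclic); the three alkenes and the fully substituted C1 and C5 limit the rotamers, and high dilution with slow addition disfavours dimers. The new stereocentre C4 is controlled by the chiral ligand on chromium (reagent control); the antipode that delivers C3 to the face giving 4R, syn to the C5 oxygen, is to be chosen in a pilot comparison. The substrate bias (Felkin–Anh, C5–OSiEt3 anti to the incoming carbon) is weak because methyl and ring alkenyl on C5 are close in size. Chemoselectivity is secured by the organochromium reagent, which adds only to the aldehyde and leaves ethers, silyl ethers and alkenes alone. The aldehyde cannot enolise or epimerise because C5 is quaternary, and the bulky silyl ether blocks an α-ketol shift.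

Step 21
Reactants: 30 macrocyclic C4 allylic alcohol; 31 3-methylbut-2-enoyl chloride
Product: 32 C4 3-methylbut-2-enoate of 30
Conditions: 31 (3 equiv), DMAP, pyridine, CH2Cl2, 0 °C to rt
Reagents that add atoms: none
Why: Nucleophile-catalysed acylation of the only free hydroxyl; pyridine instead of a trialkylamine limits γ-deprotonation to the vinylketene, which would give the deconjugated ester.

Step 22
Reactants: 32 C4 3-methylbut-2-enoate of 30
Product: 33 C8 alcohol (8-de-O-benzylated 32)
Conditions: DDQ, CH2Cl2/aq. phosphate buffer pH 7, 0 °C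
Reagents that add atoms: none
Why: Oxidative cleavage of the 4-methoxybenzyl ether by hydride abstraction at the benzylic carbon and hydrolysis; silyl ethers and the ester are inert, and any over-oxidation at C8 leads to the product of step 23.

Step 23
Reactants: 33 C8 alcohol
Product: 34 cross-conjugated dienone (3′,9-CH2 bis-tert-butyldimethylsilyl, 5-triethylsilyl ether of the target)
Conditions: Dess–Martin periodinane, pyridine, CH2Cl2, 0 °C to rt
Reagents that add atoms: none
Why: Buffered oxidation of the bis-allylic alcohol to the ketone; both C8 epimers converge here, and no other oxidisable hydroxyl is free.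

Step 24
Reactants: 34 cross-conjugated dienone
Product: 35 target, (1S,2E,4R,5R,6E,9Z)-5-hydroxy-9-(hydroxymethyl)-1-[(3S)-3-hydroxy-4-methylpent-4-en-1-yl]-1,5-dimethyl-8-oxocycloundeca-2,6,9-trien-4-yl 3-methylbut-2-enoate
Conditions: HF·pyridine, pyridine, THF, 0 °C to rt
Reagents that add atoms: none
Why: Buffered fluoride cleaves the primary and secondary tert-butyldimethylsilyl ethers and the tertiary triethylsilyl ether under mildly acidic conditions that avoid base-induced acyl migration or conjugate addition.

## Compound list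

1 | geraniol, (E)-3,7-dimethylocta-2,6-dien-1-ol | CC(C)=CCC/C(C)=C/CO | starting material
2 | (2S,3S)-2,3-epoxygeraniol, [(2S,3S)-3-methyl-3-(4-methylpent-3-en-1-yl)oxiran-2-yl]methanol | OC[C@@H]1O[C@@]1(C)CCC=C(C)C | intermediate
3 | tert-butyldimethyl{[(2S,3S)-3-methyl-3-(4-methylpent-3-en-1-yl)oxiran-2-yl]methoxy}silane | CC(C)(C)[Si](C)(C)OC[C@@H]1O[C@@]1(C)CCC=C(C)C | intermediate
4 | (S)-2-[(tert-butyldimethylsilyloxy)methyl]-2,6-dimethylhept-5-enal | O=C[C@](C)(CO[Si](C)(C)C(C)(C)C)CCC=C(C)C | intermediate
5 | (R)-tert-butyl[(2-ethynyl-2,6-dimethylhept-5-en-1-yl)oxy]dimethylsilane | C#C[C@](C)(CO[Si](C)(C)C(C)(C)C)CCC=C(C)C | intermediate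
6 | (R)-2-ethynyl-2,6-dimethylhept-5-en-1-ol | C#C[C@](C)(CO)CCC=C(C)C | intermediate
7 | (R)-2-ethynyl-2,6-dimethylhept-5-enal | C#C[C@](C)(C=O)CCC=C(C)C | intermediate
8 | (3S)-3-ethynyl-1-methoxy-3,7-dimethylocta-1,6-diene (E/Z enol ether) | C#C[C@](C)(C=COC)CCC=C(C)C | intermediate
9 | (S)-3-ethynyl-3,7-dimethyloct-6-enal | C#C[C@](C)(CC=O)CCC=C(C)C | intermediate
10 | ethyl (triphenylphosphoranylidene)acetate | CCOC(=O)C=P(c1ccccc1)(c1ccccc1)c1ccccc1 | starting material
11 | ethyl iodo(triphenylphosphoranylidene)acetate | CCOC(=O)C(I)=P(c1ccccc1)(c1ccccc1)c1ccccc1 | intermediate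
12 | ethyl (2Z,5S)-5-ethynyl-2-iodo-5,9-dimethyldeca-2,8-dienoate | CCOC(=O)/C(I)=C/C[C@@](C)(C#C)CCC=C(C)C | intermediate
13 | (2Z,5S)-5-ethynyl-2-iodo-5,9-dimethyldeca-2,8-dien-1-ol | OC/C(I)=C/C[C@@](C)(C#C)CCC=C(C)C | intermediate
14 | (2Z,5S)-7-[(2S)-3,3-dimethyloxiran-2-yl]-5-ethynyl-2-iodo-5-methylhept-2-en-1-ol | OC/C(I)=C/C[C@@](C)(C#C)CC[C@@H]1OC1(C)C | intermediate
15 | (2Z,5S,8S)-5-ethynyl-2-iodo-5,9-dimethyl-1,8-bis(trimethylsilyloxy)deca-2,9-diene | C[Si](C)(C)OC/C(I)=C/C[C@@](C)(C#C)CC[C@H](O[Si](C)(C)C)C(C)=C | intermediate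
16 | (2Z,5S,8S)-5-ethynyl-2-iodo-5,9-dimethyldeca-2,9-diene-1,8-diol | OC/C(I)=C/C[C@@](C)(C#C)CC[C@H](O)C(C)=C | intermediate
17 | (2Z,5S,8S)-1,8-bis(tert-butyldimethylsilyloxy)-5-ethynyl-2-iodo-5,9-dimethyldeca-2,9-diene | CC(C)(C)[Si](C)(C)OC/C(I)=C/C[C@@](C)(C#C)CC[C@H](O[Si](C)(C)C(C)(C)C)C(C)=C | intermediate
18 | (S)-2-methylglycidol, [(2S)-2-methyloxiran-2-yl]methanol | OC[C@]1(C)OC1 | starting material
19 | (R)-2-methylbut-3-ene-1,2-diol | OC[C@](C)(O)C=C | intermediate
20 | crotonaldehyde, (E)-but-2-enal | C/C=C/C=O | starting material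
21 | (R,E)-4,5-dihydroxy-4-methylpent-2-enal | OC[C@](C)(O)/C=C/C=O | intermediate
22 | (R,E)-4-methyl-4,5-bis(triethylsilyloxy)pent-2-enal | CC[Si](CC)(CC)OC[C@](C)(O[Si](CC)(CC)CC)/C=C/C=O | intermediate
23 | (Z)-alkenylchromium dichloride from 17 (chromium at C9, cis to C11) | CC(C)(C)[Si](C)(C)OC/C(=C/C[C@@](C)(C#C)CC[C@H](O[Si](C)(C)C(C)(C)C)C(C)=C)[Cr](Cl)Cl | intermediate
24 | seco alkynol (1S,5R,8R,3′S): C1 with methyl, ethynyl, C11H2 and the (3S)-3-(tert-butyldimethylsilyloxy)-4-methylpent-4-enyl chain; (9Z)-C9=C10 with CH2OSiMe2t-Bu on C9; C8–OH; (6E)-C6=C7; C5(CH3)(OSiEt3); C4H2OSiEt3 | C=C(C)[C@@H](O[Si](C)(C)C(C)(C)C)CC[C@](C/C=C(/CO[Si](C)(C)C(C)(C)C)[C@H](O)/C=C/[C@@](C)(O[Si](CC)(CC)CC)CO[Si](CC)(CC)CC)(C)C#C | intermediate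
25 | 8-O-(4-methoxybenzyl) ether of 24 | C=C(C)[C@@H](O[Si](C)(C)C(C)(C)C)CC[C@](C/C=C(/CO[Si](C)(C)C(C)(C)C)[C@H](OCc1ccc(OC)cc1)/C=C/[C@@](C)(O[Si](CC)(CC)CC)CO[Si](CC)(CC)CC)(C)C#C | intermediate
26 | (E)-C3-alkenyl(chlorido)zirconocene from 25 | C=C(C)[C@@H](O[Si](C)(C)C(C)(C)C)CC[C@](C/C=C(/CO[Si](C)(C)C(C)(C)C)[C@H](OCc1ccc(OC)cc1)/C=C/[C@@](C)(O[Si](CC)(CC)CC)CO[Si](CC)(CC)CC)(C)/C=C/[Zr](Cl)(C1C=CC=C1)C1C=CC=C1 | intermediate
27 | seco C3 (E)-vinyl iodide with C4H2OSiEt3 (other groups as in 25) | C=C(C)[C@@H](O[Si](C)(C)C(C)(C)C)CC[C@](C/C=C(/CO[Si](C)(C)C(C)(C)C)[C@H](OCc1ccc(OC)cc1)/C=C/[C@@](C)(O[Si](CC)(CC)CC)CO[Si](CC)(CC)CC)(C)/C=C/I | intermediate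
28 | seco C3 (E)-vinyl iodide C4 aldehyde (1S,5R,8R,3′S; 3′-OSiMe2t-Bu, 9-CH2OSiMe2t-Bu, 8-O-(4-methoxybenzyl), 5-OSiEt3) | C=C(C)[C@@H](O[Si](C)(C)C(C)(C)C)CC[C@](C/C=C(/CO[Si](C)(C)C(C)(C)C)[C@H](OCc1ccc(OC)cc1)/C=C/[C@@](C)(O[Si](CC)(CC)CC)C=O)(C)/C=C/I | intermediate
29 | (E)-C3-alkenylchromium dichloride from 28 | C=C(C)[C@@H](O[Si](C)(C)C(C)(C)C)CC[C@](C/C=C(/CO[Si](C)(C)C(C)(C)C)[C@H](OCc1ccc(OC)cc1)/C=C/[C@@](C)(O[Si](CC)(CC)CC)C=O)(C)/C=C/[Cr](Cl)Cl | intermediate
30 | (1S,2E,4R,5R,6E,8R,9Z)-1-[(3S)-3-(tert-butyldimethylsilyloxy)-4-methylpent-4-en-1-yl]-9-[(tert-butyldimethylsilyloxy)methyl]-8-[(4-methoxybenzyl)oxy]-1,5-dimethyl-5-(triethylsilyloxy)cycloundeca-2,6,9-trien-4-ol | C=C(C)[C@@H](O[Si](C)(C)C(C)(C)C)CC[C@]1(C)/C=C/[C@@H](O)[C@](C)(O[Si](CC)(CC)CC)/C=C/[C@@H](OCc2ccc(OC)cc2)/C(CO[Si](C)(C)C(C)(C)C)=C\C1 | intermediate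
31 | 3-methylbut-2-enoyl chloride | CC(C)=CC(=O)Cl | starting material
32 | C4 3-methylbut-2-enoate of 30 (4R) | C=C(C)[C@@H](O[Si](C)(C)C(C)(C)C)CC[C@]1(C)/C=C/[C@@H](OC(=O)C=C(C)C)[C@](C)(O[Si](CC)(CC)CC)/C=C/[C@@H](OCc2ccc(OC)cc2)/C(CO[Si](C)(C)C(C)(C)C)=C\C1 | intermediate
33 | C8 alcohol (8R drawn) obtained from 32 by loss of the 4-methoxybenzyl group | C=C(C)[C@@H](O[Si](C)(C)C(C)(C)C)CC[C@]1(C)/C=C/[C@@H](OC(=O)C=C(C)C)[C@](C)(O[Si](CC)(CC)CC)/C=C/[C@@H](O)/C(CO[Si](C)(C)C(C)(C)C)=C\C1 | intermediate
34 | C8 ketone: 3′-O- and 9-CH2O-bis(tert-butyldimethylsilyl), 5-O-triethylsilyl ether of the target | C=C(C)[C@@H](O[Si](C)(C)C(C)(C)C)CC[C@]1(C)/C=C/[C@@H](OC(=O)C=C(C)C)[C@](C)(O[Si](CC)(CC)CC)/C=C/C(=O)/C(CO[Si](C)(C)C(C)(C)C)=C\C1 | intermediate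
35 | (1S,2E,4R,5R,6E,9Z)-5-hydroxy-9-(hydroxymethyl)-1-[(3S)-3-hydroxy-4-methylpent-4-en-1-yl]-1,5-dimethyl-8-oxocycloundeca-2,6,9-trien-4-yl 3-methylbut-2-enoate | C=C(C)[C@@H](O)CC[C@]1(C)/C=C/[C@@H](OC(=O)C=C(C)C)[C@](C)(O)/C=C/C(=O)/C(CO)=C\C1 | target

## Step count and least certain steps

Total: 24 steps. Longest linear sequence: 21 steps (steps 1–12 and 16–24, from 1); the three steps 13–15 make the C4–C8 fragment.

**Step 20 (key step).** The likely failures are poor facial selectivity at C4 and competing intermolecular coupling or reduction of the iodide. The ligand may have to override a Felkin–Anh preference that places the ring alkenyl group inside, and the two C8 epimers of 28 need not respond alike. Fallback: starting from 28, the ring is closed without ligand (CrCl2, catalytic NiCl2, DMSO, high dilution), accepting 30 together with its C4 epimer F1. The mixture is oxidised with Dess–Martin periodinane to the macrocyclic enone F2. F2 is then reduced at −78 °C with NaBH4/CeCl3 or LiBH(s-Bu)3. Hydride attack anti to the C5 silyloxy group, with the ring carbon C6 inside, should give the 4R alcohol; this is the same substrate bias that disfavours 4R in the carbon–carbon bond formation. The route is rejoined at 30.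

**Step 16.** The terminal alkyne may interfere with the alkenylnickel intermediate (five-membered carbometalation onto C2≡C3), and oxidative addition at the α-branched iodide may be slow, so that protodeiodination wins. Fallback: starting from 17, the alkyne is silylated (LiN(SiMe3)2, Me3SiCl, THF, −78 °C) to the trimethylsilylalkyne F3. Iodine–lithium exchange (t-BuLi, Et2O, −78 °C) and addition to 22 give the silylated alkynol F4. K2CO3 in MeOH at 0 °C removes the alkynyl silyl group and returns to 24.

**Step 19.** Silyl transfer from the neopentyl-like C4 oxygen to the activated sulfoxide may be slow, leading to incomplete conversion or to partial loss of the tertiary triethylsilyl ether at higher temperature. Fallback: starting from 27, the primary triethylsilyl ether is cleaved with pyridine-buffered HF·pyridine in THF at 0 °C to the C4 alcohol F5, which is oxidised with Dess–Martin periodinane to 28.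

**Step 21.** The acylating species may be γ-deprotonated to a vinylketene, which would give the deconjugated ester, and the hindered hydroxyl may react slowly. Fallback: starting from 30, esterification with (EtO)2P(O)CH2CO2H (DCC, DMAP) gives the phosphonoacetate F6. Horner–Wadsworth–Emmons reaction with acetone (NaH, THF) then builds the 3-methylbut-2-enoate and returns to 32.

**Step 14.** Catalyst turnover may be low because the alkene sits on a fully substituted carbinol carbon and the diol can bind ruthenium, and 20 may homodimerise. Fallback: starting from 19, double silylation (Et3SiOTf, 2,6-lutidine) gives the bis(triethylsilyl) ether F7. Ozonolysis (O3, then PPh3) gives the α-silyloxy aldehyde F8. Wittig reaction with Ph3P=CHCHO in toluene at 80 °C returns to 22.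

## Further compounds

F1 | step 20 | C4 epimer (4S) of 30 | C=C(C)[C@@H](O[Si](C)(C)C(C)(C)C)CC[C@]1(C)/C=C/[C@H](O)[C@](C)(O[Si](CC)(CC)CC)/C=C/[C@@H](OCc2ccc(OC)cc2)/C(CO[Si](C)(C)C(C)(C)C)=C\C1
F2 | step 20 | macrocyclic C4 ketone (enone) corresponding to 30 | C=C(C)[C@@H](O[Si](C)(C)C(C)(C)C)CC[C@]1(C)/C=C/C(=O)[C@](C)(O[Si](CC)(CC)CC)/C=C/[C@@H](OCc2ccc(OC)cc2)/C(CO[Si](C)(C)C(C)(C)C)=C\C1
F3 | step 16 | (trimethylsilyl)alkyne of 17 | CC(C)(C)[Si](C)(C)OC/C(I)=C/C[C@@](C)(C#C[Si](C)(C)C)CC[C@H](O[Si](C)(C)C(C)(C)C)C(C)=C
F4 | step 16 | (trimethylsilyl)alkyne of 24 | C=C(C)[C@@H](O[Si](C)(C)C(C)(C)C)CC[C@](C/C=C(/CO[Si](C)(C)C(C)(C)C)[C@H](O)/C=C/[C@@](C)(O[Si](CC)(CC)CC)CO[Si](CC)(CC)CC)(C)C#C[Si](C)(C)C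
F5 | step 19 | C4 primary alcohol from 27 | C=C(C)[C@@H](O[Si](C)(C)C(C)(C)C)CC[C@](C/C=C(/CO[Si](C)(C)C(C)(C)C)[C@H](OCc1ccc(OC)cc1)/C=C/[C@@](C)(O[Si](CC)(CC)CC)CO)(C)/C=C/I
F6 | step 21 | C4 (diethoxyphosphoryl)acetate of 30 | C=C(C)[C@@H](O[Si](C)(C)C(C)(C)C)CC[C@]1(C)/C=C/[C@@H](OC(=O)CP(=O)(OCC)OCC)[C@](C)(O[Si](CC)(CC)CC)/C=C/[C@@H](OCc2ccc(OC)cc2)/C(CO[Si](C)(C)C(C)(C)C)=C\C1
F7 | step 14 | (R)-2-methyl-1,2-bis(triethylsilyloxy)but-3-ene | CC[Si](CC)(CC)OC[C@](C)(O[Si](CC)(CC)CC)C=C
F8 | step 14 | (S)-2-methyl-2,3-bis(triethylsilyloxy)propanal | CC[Si](CC)(CC)OC[C@](C)(O[Si](CC)(CC)CC)C=O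
A1 | alternative 1 | C8 carbinol with C9 methyl ester and C2≡C3 silylalkyne (alkene E by the sequence rules, C8 cis to C11) | C=C(C)[C@@H](O[Si](C)(C)C(C)(C)C)CC[C@](C/C=C(\[C@H](O)/C=C/[C@@](C)(O[Si](CC)(CC)CC)COCc1ccc(OC)cc1)C(=O)OC)(C)C#C[Si](C)(C)C
A2 | alternative 1 | tert-butyl{[(3S,6R)-6-(iodomethyl)-2,6-dimethyl-8-(trimethylsilyl)oct-1-en-7-yn-3-yl]oxy}dimethylsilane | C=C(C)[C@@H](O[Si](C)(C)C(C)(C)C)CC[C@](CI)(C)C#C[Si](C)(C)C
A3 | alternative 1 | methyl propiolate | C#CC(=O)OC
A4 | alternative 1 | (R,E)-5-[(4-methoxybenzyl)oxy]-4-methyl-4-(triethylsilyloxy)pent-2-enal | O=C/C=C/[C@@](C)(O[Si](CC)(CC)CC)COCc1ccc(OC)cc1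
A5 | alternative 2 | isoxazoline-bridged cycloundecadiene | C=C(C)[C@@H](O[Si](C)(C)C(C)(C)C)CC[C@]1(C)/C=C/[C@@H](OC(=O)C=C(C)C)[C@](C)(O)[C@@H]2CC(=NO2)/C(CO[Si](C)(C)C(C)(C)C)=C\C1
A6 | alternative 2 | acyclic C8 aldoxime with C6=C7 vinyl group | C=C(C)[C@@H](O[Si](C)(C)C(C)(C)C)CC[C@](C/C=C(/CO[Si](C)(C)C(C)(C)C)C=NO)(C)/C=C/[C@@H](OC(=O)C=C(C)C)[C@](C)(O)C=C
A7 | alternative 2 | conjugated C8 nitrile oxide from A6 | C=C(C)[C@@H](O[Si](C)(C)C(C)(C)C)CC[C@](C/C=C(/CO[Si](C)(C)C(C)(C)C)C#[N+][O-])(C)/C=C/[C@@H](OC(=O)C=C(C)C)[C@](C)(O)C=C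
A8 | alternative 3 | bis(tert-butyldimethylsilyl) ether of the target | C=C(C)[C@@H](O[Si](C)(C)C(C)(C)C)CC[C@]1(C)/C=C/[C@@H](OC(=O)C=C(C)C)[C@](C)(O)/C=C/C(=O)/C(CO[Si](C)(C)C(C)(C)C)=C\C1
A9 | alternative 3 | acyclic C9 (Z)-vinyl iodide C7 (E)-vinylstannane | C=C(C)[C@@H](O[Si](C)(C)C(C)(C)C)CC[C@](C/C=C(\I)CO[Si](C)(C)C(C)(C)C)(C)/C=C/[C@@H](OC(=O)C=C(C)C)[C@](C)(O)/C=C/[Sn](CCCC)(CCCC)CCCC
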